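**Plan**

Rings are lettered A to E from the 3,5-dihydroxyphenoxy end; the ether links are A1–O–B1, B6–O–C1, C4–O–D1 and D6–O–E1.
- Retrosynthesis cuts the C4–O bond of the ring C/ring D ether first (A–B–C aryl bromide plus D–E phenol). It then cuts A–O–B (boronic acid coupling) and B–O–C (SNAr on an ortho-fluorobenzaldehyde); each oxygen at a doubly flanked carbon comes from a formyl group by Baeyer–Villiger oxidation.
- Ring E is built, not coupled. It is a phloroglucinol whose C-1 carries the ring-D oxygen between the hydroxylated C-2 and C-6. That makes C-2/C-1/C-6 an O-substituted malonyl unit and C-3/C-4/C-5 an acetone unit, so the C2–C3 and C6–C5 bonds are cut back to an aryloxymalonate and dimethyl 3-oxoglutarate.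
- Forward: ring D phenol from 2,4,6-trihydroxybenzaldehyde, then the aryloxymalonate, then ring E by double Claisen condensation, benzylation, ester removal and deallylation. Separately, ring C phenol plus ring B fluoroaldehyde, then ring A. The two fragments are joined by copper-catalysed etherification and the benzyl groups are removed by hydrogenolysis.
- Stereochemistry: the target has no stereocentre, so none has to be set.

Key step: step 7

Assumption: both annulation partners are used as methyl esters so that methoxide is the only alkoxide present, the malonate is introduced as its chloride to avoid halogen transfer to the electron-rich phenoxide, and the central oxygen of ring D is masked as an allyl ether so that it can later be freed without acid.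

**Route**

Step 1
Reactants: 1 2,4,6-trihydroxybenzaldehyde
Product: 2 2,4-bis(benzyloxy)-6-hydroxybenzaldehyde
Conditions: BnBr (2.05 equiv), K2CO3, DMF, 0 °C to rt
Reagents that add atoms: benzyl bromide, BrCc1ccccc1
Why: Williamson etherification in which the para hydroxyl and one ortho hydroxyl react, while the remaining ortho hydroxyl, held in a hydrogen bond to the formyl oxygen, should stay free.

Step 2
Reactants: 2 2,4-bis(benzyloxy)-6-hydroxybenzaldehyde
Product: 3 2,4-bis(benzyloxy)-6-(methoxymethoxy)benzaldehyde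
Conditions: NaH, DMF, 0 °C; then MOMCl, 0 °C to rt
Reagents that add atoms: chloromethyl methyl ether, COCCl
Why: irreversible deprotonation breaks the chelate and the phenoxide is O-alkylated by the α-chloro ether (Williamson-type acetal formation), giving a temporary group that survives peracid and carbonate.

Step 3
Reactants: 3 2,4-bis(benzyloxy)-6-(methoxymethoxy)benzaldehyde
Product: 5 2,4-bis(benzyloxy)-6-(methoxymethoxy)phenol, via aryl formate 4 (not isolated)
Conditions: mCPBA, CH2Cl2, 0 °C to rt; then K2CO3 (cat.), MeOH, 0 °C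
Reagents that add atoms: 3-chloroperoxybenzoic acid, O=C(OO)c1cccc(Cl)c1
Why: Baeyer–Villiger oxidation in which the electron-rich trioxygenated aryl group migrates in preference to hydride, followed by methanolysis of the formate.

Step 4
Reactants: 5 2,4-bis(benzyloxy)-6-(methoxymethoxy)phenol
Product: 6 2-(allyloxy)-1,5-bis(benzyloxy)-3-(methoxymethoxy)benzene
Conditions: allyl bromide, K2CO3, DMF, rt
Reagents that add atoms: allyl bromide, C=CCBr
Why: Williamson etherification of the only free phenol, which places a group removable under neutral conditions on the future C-1 oxygen of ring D.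

Step 5
Reactants: 6 2-(allyloxy)-1,5-bis(benzyloxy)-3-(methoxymethoxy)benzene
Product: 7 2-(allyloxy)-3,5-bis(benzyloxy)phenol
Conditions: HCl (cat.), MeOH, 45 °C
Reagents that add atoms: none
Why: acid-catalysed acetal exchange with methanol removes the methoxymethyl group, while allyl and benzyl aryl ethers are stable to dilute acid.

Step 6
Reactants: 7 2-(allyloxy)-3,5-bis(benzyloxy)phenol; 8 dimethyl chloromalonate
Product: 9 dimethyl 2-[2-(allyloxy)-3,5-bis(benzyloxy)phenoxy]malonate
Conditions: K2CO3, acetone, reflux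
Reagents that add atoms: none
Why: SN2 O-alkylation of the phenoxide by the doubly activated secondary chloride, the standard entry to aryloxymalonates from ortho-alkoxyphenols.

Step 7
Reactants: 9 dimethyl 2-[2-(allyloxy)-3,5-bis(benzyloxy)phenoxy]malonate; 10 dimethyl 3-oxoglutarate
Product: 12 dimethyl 5-[2-(allyloxy)-3,5-bis(benzyloxy)phenoxy]-2,4,6-trihydroxyisophthalate, via open-chain diketo triester 11 (not isolated)
Conditions: NaOMe (4 equiv), toluene–MeOH, 10 (2 equiv) added slowly at 105 °C with distillation of MeOH; then cold 1 M HCl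
Reagents that add atoms: none
Why: Proposed new method: under excess methoxide the enolate of 10 should attack one ester carbonyl of 9 (intermolecular Claisen condensation; the α-aryloxy group raises the electrophilicity of the ester and, at 105 °C, the malonate enolate can also lose methoxide by an E1cB step to a ketene that the same nucleophile traps) to give the open-chain diketo triester 11, whose second activated methylene then attacks the remaining malonate ester. This Dieckmann closure is 6-exo-trig, forms the ring-E C2–C3 and C6–C5 bonds in turn, and after loss of the second methoxide and enolisation leaves ring E as an aromatic tris-phenoxide. The closest known reaction is the alkoxide-mediated condensation of dialkyl malonates with acetonedicarboxylates to 2,4,6-trihydroxyisophthalates; what is new is the oxygen substituent on the malonate carbon. No stereocentre is formed. The step needs C- over O-acylation in the closure and cross- over self-condensation of 10: a 4-hydroxy-2-pyranone from O-attack is reopened by methoxide whereas the aromatic trianion is an irreversible sink, and slow addition of 10 into excess base keeps it fully enolised so that its ketone is masked against aldol self-condensation. Because the ether oxygen already sits on the future C-1 from step 6, no aryl C–O bond has to be made at this doubly flanked carbon.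

Step 8
Reactants: 12 dimethyl 5-[2-(allyloxy)-3,5-bis(benzyloxy)phenoxy]-2,4,6-trihydroxyisophthalate
Product: 13 dimethyl 5-[2-(allyloxy)-3,5-bis(benzyloxy)phenoxy]-2,4,6-tris(benzyloxy)isophthalate
Conditions: BnBr (3.6 equiv), K2CO3, DMF, 60 °C
Reagents that add atoms: benzyl bromide, BrCc1ccccc1
Why: Williamson etherification of the three chelated phenols, done while the two remaining ring positions still carry ester groups so that C-benzylation of the phloroglucinol nucleus cannot compete.

Step 9
Reactants: 13 dimethyl 5-[2-(allyloxy)-3,5-bis(benzyloxy)phenoxy]-2,4,6-tris(benzyloxy)isophthalate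
Product: 15 2-[2-(allyloxy)-3,5-bis(benzyloxy)phenoxy]-1,3,5-tris(benzyloxy)benzene, via isophthalic diacid 14 (not isolated)
Conditions: KOH, H2O–MeOH–1,4-dioxane, reflux; then aq. HCl to pH 1, 60 °C
Reagents that add atoms: none
Why: saponification of the two hindered methyl esters, followed by acid-promoted protodecarboxylation, which 2,6-dialkoxybenzoic acids undergo readily by ipso protonation of the electron-rich ring.

Step 10
Reactants: 15 2-[2-(allyloxy)-3,5-bis(benzyloxy)phenoxy]-1,3,5-tris(benzyloxy)benzene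
Product: 16 2,4-bis(benzyloxy)-6-[2,4,6-tris(benzyloxy)phenoxy]phenol
Conditions: Pd(PPh3)4 (5 mol %), morpholine, THF, rt
Reagents that add atoms: none
Why: Tsuji–Trost deallylation, in which zerovalent palladium ionises the allyl aryl ether and morpholine captures the allyl group, freeing the C-1 hydroxyl of ring D without touching benzyl or diaryl ethers.

Step 11
Reactants: 17 5-fluororesorcinol
Product: 18 1,3-bis(benzyloxy)-5-fluorobenzene
Conditions: BnBr (2.2 equiv), K2CO3, DMF, 60 °C
Reagents that add atoms: benzyl bromide, BrCc1ccccc1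
Why: twofold Williamson etherification of a simple resorcinol.

Step 12
Reactants: 18 1,3-bis(benzyloxy)-5-fluorobenzene
Product: 20 2,4-bis(benzyloxy)-6-fluorobenzaldehyde, via aryl iminium chloride 19 (not isolated)
Conditions: POCl3, DMF, 0 to 70 °C; then H2O
Reagents that add atoms: N,N-dimethylformamide, CN(C)C=O; water, O
Why: Vilsmeier–Haack formylation, expected mainly at one of the two equivalent positions para to a benzyloxy group and next to the small fluorine, not at the crowded position between the two benzyloxy groups; the minor isomer is to be removed by chromatography.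

Step 13
Reactants: 21 4-bromo-2,6-difluorobenzaldehyde
Product: 22 2,6-bis(benzyloxy)-4-bromobenzaldehyde
Conditions: BnOH (2.3 equiv), NaH, THF–DMF, 0 to 50 °C
Reagents that add atoms: benzyl alcohol, OCc1ccccc1
Why: twofold SNAr of sodium benzyloxide at the two fluorines ortho to the formyl group; fluoride leaves far faster than bromide in addition–elimination, so the para bromine should be kept.

Step 14
Reactants: 22 2,6-bis(benzyloxy)-4-bromobenzaldehyde
Product: 24 2,6-bis(benzyloxy)-4-bromophenol, via aryl formate 23 (not isolated)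
Conditions: mCPBA, CH2Cl2, 0 °C to rt; then K2CO3 (cat.), MeOH, 0 °C
Reagents that add atoms: 3-chloroperoxybenzoic acid, O=C(OO)c1cccc(Cl)c1
Why: Baeyer–Villiger oxidation with migration of the 2,6-dialkoxyaryl group and methanolysis of the formate, giving the ring-C phenol flanked by two benzyloxy groups.

Step 15
Reactants: 24 2,6-bis(benzyloxy)-4-bromophenol; 20 2,4-bis(benzyloxy)-6-fluorobenzaldehyde
Product: 25 2,4-bis(benzyloxy)-6-[2,6-bis(benzyloxy)-4-bromophenoxy]benzaldehyde
Conditions: Cs2CO3, DMSO, 100 °C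
Reagents that add atoms: none
Why: SNAr of the caesium phenoxide at the fluorine ortho to the formyl group; the two benzyloxy groups sit meta to the site of attack, where they do not destabilise the Meisenheimer intermediate, and the unactivated bromide is inert.

Step 16
Reactants: 25 2,4-bis(benzyloxy)-6-[2,6-bis(benzyloxy)-4-bromophenoxy]benzaldehyde
Product: 27 2,4-bis(benzyloxy)-6-[2,6-bis(benzyloxy)-4-bromophenoxy]phenol, via aryl formate 26 (not isolated)
Conditions: mCPBA, CH2Cl2, 0 °C to rt; then K2CO3 (cat.), MeOH, 0 °C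
Reagents that add atoms: 3-chloroperoxybenzoic acid, O=C(OO)c1cccc(Cl)c1
Why: a second Baeyer–Villiger oxidation and methanolysis turn the formyl carbon of ring B into its hydroxylated C-1.

Step 17
Reactants: 27 2,4-bis(benzyloxy)-6-[2,6-bis(benzyloxy)-4-bromophenoxy]phenol; 28 3,5-bis(benzyloxy)phenylboronic acid
Product: 29 1,3-bis(benzyloxy)-2-{3,5-bis(benzyloxy)-2-[3,5-bis(benzyloxy)phenoxy]phenoxy}-5-bromobenzene
Conditions: Cu(OAc)2 (1 equiv), pyridine, 4 Å MS, CH2Cl2, O2 (1 atm), rt
Reagents that add atoms: none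
Why: Chan–Lam coupling, which accepts phenols with two ortho substituents when the boronic acid is unhindered and leaves the aryl bromide untouched at room temperature; dioxygen returns copper to the divalent state.

Step 18
Reactants: 29 1,3-bis(benzyloxy)-2-{3,5-bis(benzyloxy)-2-[3,5-bis(benzyloxy)phenoxy]phenoxy}-5-bromobenzene; 16 2,4-bis(benzyloxy)-6-[2,4,6-tris(benzyloxy)phenoxy]phenol
Product: 30 undeca-O-benzyl ether of the target pentamer
Conditions: CuI (10 mol %), picolinic acid (20 mol %), K3PO4, DMSO, 100 °C, Ar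
Reagents that add atoms: none
Why: Ullmann-type C–O coupling with monovalent copper and picolinic acid, a ligand system suited to di-ortho-substituted phenols, here meeting an aryl bromide that has no ortho substituent.

Step 19
Reactants: 30 undeca-O-benzyl ether of the target pentamer
Product: 31 5-{2,4-dihydroxy-6-[2,6-dihydroxy-4-(2,4-dihydroxy-6-(2,4,6-trihydroxyphenoxy)phenoxy)phenoxy]phenoxy}benzene-1,3-diol
Conditions: H2 (1 atm), 10% Pd/C, THF–MeOH, rt
Reagents that add atoms: none
Why: hydrogenolysis of all eleven benzyl aryl ethers, to which the four diaryl ether bonds are inert.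

**Compound list**

1 | 2,4,6-trihydroxybenzaldehyde | O=Cc1c(O)cc(O)cc1O | starting material
2 | 2,4-bis(benzyloxy)-6-hydroxybenzaldehyde | O=Cc1c(O)cc(OCc2ccccc2)cc1OCc1ccccc1 | intermediate
3 | 2,4-bis(benzyloxy)-6-(methoxymethoxy)benzaldehyde | COCOc1cc(OCc2ccccc2)cc(OCc2ccccc2)c1C=O | intermediate
4 | 2,4-bis(benzyloxy)-6-(methoxymethoxy)phenyl formate | COCOc1cc(OCc2ccccc2)cc(OCc2ccccc2)c1OC=O | intermediate (not isolated)
5 | 2,4-bis(benzyloxy)-6-(methoxymethoxy)phenol | COCOc1cc(OCc2ccccc2)cc(OCc2ccccc2)c1O | intermediate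
6 | 2-(allyloxy)-1,5-bis(benzyloxy)-3-(methoxymethoxy)benzene | COCOc1cc(OCc2ccccc2)cc(OCc2ccccc2)c1OCC=C | intermediate
7 | 2-(allyloxy)-3,5-bis(benzyloxy)phenol | Oc1cc(OCc2ccccc2)cc(OCc2ccccc2)c1OCC=C | intermediate
8 | dimethyl chloromalonate | COC(=O)C(Cl)C(=O)OC | starting material
9 | dimethyl 2-[2-(allyloxy)-3,5-bis(benzyloxy)phenoxy]malonate | COC(=O)C(Oc1cc(OCc2ccccc2)cc(OCc2ccccc2)c1OCC=C)C(=O)OC | intermediate
10 | dimethyl 3-oxoglutarate | COC(=O)CC(=O)CC(=O)OC | starting material
11 | trimethyl 1-[2-(allyloxy)-3,5-bis(benzyloxy)phenoxy]-2,4-dioxopentane-1,3,5-tricarboxylate | COC(=O)CC(=O)C(C(=O)OC)C(=O)C(Oc1cc(OCc2ccccc2)cc(OCc2ccccc2)c1OCC=C)C(=O)OC | intermediate (not isolated)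
12 | dimethyl 5-[2-(allyloxy)-3,5-bis(benzyloxy)phenoxy]-2,4,6-trihydroxyisophthalate | COC(=O)c1c(O)c(C(=O)OC)c(O)c(Oc2cc(OCc3ccccc3)cc(OCc3ccccc3)c2OCC=C)c1O | intermediate
13 | dimethyl 5-[2-(allyloxy)-3,5-bis(benzyloxy)phenoxy]-2,4,6-tris(benzyloxy)isophthalate | COC(=O)c1c(OCc2ccccc2)c(C(=O)OC)c(OCc2ccccc2)c(Oc2cc(OCc3ccccc3)cc(OCc3ccccc3)c2OCC=C)c1OCc1ccccc1 | intermediate
14 | 5-[2-(allyloxy)-3,5-bis(benzyloxy)phenoxy]-2,4,6-tris(benzyloxy)isophthalic acid | OC(=O)c1c(OCc2ccccc2)c(C(=O)O)c(OCc2ccccc2)c(Oc2cc(OCc3ccccc3)cc(OCc3ccccc3)c2OCC=C)c1OCc1ccccc1 | intermediate (not isolated)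
15 | 2-[2-(allyloxy)-3,5-bis(benzyloxy)phenoxy]-1,3,5-tris(benzyloxy)benzene | C=CCOc1c(OCc2ccccc2)cc(OCc2ccccc2)cc1Oc1c(OCc2ccccc2)cc(OCc2ccccc2)cc1OCc1ccccc1 | intermediate
16 | 2,4-bis(benzyloxy)-6-[2,4,6-tris(benzyloxy)phenoxy]phenol | Oc1c(OCc2ccccc2)cc(OCc2ccccc2)cc1Oc1c(OCc2ccccc2)cc(OCc2ccccc2)cc1OCc1ccccc1 | intermediate
17 | 5-fluororesorcinol (5-fluorobenzene-1,3-diol) | Oc1cc(O)cc(F)c1 | starting material
18 | 1,3-bis(benzyloxy)-5-fluorobenzene | Fc1cc(OCc2ccccc2)cc(OCc2ccccc2)c1 | intermediate
19 | N-{[2,4-bis(benzyloxy)-6-fluorophenyl]methylidene}-N-methylmethanaminium chloride | C[N+](C)=Cc1c(F)cc(OCc2ccccc2)cc1OCc1ccccc1.[Cl-] | intermediate (not isolated)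
20 | 2,4-bis(benzyloxy)-6-fluorobenzaldehyde | O=Cc1c(F)cc(OCc2ccccc2)cc1OCc1ccccc1 | intermediate
21 | 4-bromo-2,6-difluorobenzaldehyde | O=Cc1c(F)cc(Br)cc1F | starting material
22 | 2,6-bis(benzyloxy)-4-bromobenzaldehyde | O=Cc1c(OCc2ccccc2)cc(Br)cc1OCc1ccccc1 | intermediate
23 | 2,6-bis(benzyloxy)-4-bromophenyl formate | O=COc1c(OCc2ccccc2)cc(Br)cc1OCc1ccccc1 | intermediate (not isolated)
24 | 2,6-bis(benzyloxy)-4-bromophenol | Oc1c(OCc2ccccc2)cc(Br)cc1OCc1ccccc1 | intermediate
25 | 2,4-bis(benzyloxy)-6-[2,6-bis(benzyloxy)-4-bromophenoxy]benzaldehyde | O=Cc1c(Oc2c(OCc3ccccc3)cc(Br)cc2OCc2ccccc2)cc(OCc2ccccc2)cc1OCc1ccccc1 | intermediate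
26 | 2,4-bis(benzyloxy)-6-[2,6-bis(benzyloxy)-4-bromophenoxy]phenyl formate | O=COc1c(Oc2c(OCc3ccccc3)cc(Br)cc2OCc2ccccc2)cc(OCc2ccccc2)cc1OCc1ccccc1 | intermediate (not isolated)
27 | 2,4-bis(benzyloxy)-6-[2,6-bis(benzyloxy)-4-bromophenoxy]phenol | Oc1c(Oc2c(OCc3ccccc3)cc(Br)cc2OCc2ccccc2)cc(OCc2ccccc2)cc1OCc1ccccc1 | intermediate
28 | 3,5-bis(benzyloxy)phenylboronic acid | OB(O)c1cc(OCc2ccccc2)cc(OCc2ccccc2)c1 | starting material
29 | 1,3-bis(benzyloxy)-2-{3,5-bis(benzyloxy)-2-[3,5-bis(benzyloxy)phenoxy]phenoxy}-5-bromobenzene (A–B–C bromide) | Brc1cc(OCc2ccccc2)c(Oc2cc(OCc3ccccc3)cc(OCc3ccccc3)c2Oc2cc(OCc3ccccc3)cc(OCc3ccccc3)c2)c(OCc2ccccc2)c1 | intermediate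
30 | undeca-O-benzyl ether of the target (every hydroxyl of 31 as its benzyl ether) | c4ccccc4COc1cc(OCc4ccccc4)cc(Oc2c(OCc4ccccc4)cc(OCc4ccccc4)cc2Oc2c(OCc4ccccc4)cc(Oc3c(OCc4ccccc4)cc(OCc4ccccc4)cc3Oc3c(OCc4ccccc4)cc(OCc4ccccc4)cc3OCc3ccccc3)cc2OCc2ccccc2)c1 | intermediate
31 | 5-{2,4-dihydroxy-6-[2,6-dihydroxy-4-(2,4-dihydroxy-6-(2,4,6-trihydroxyphenoxy)phenoxy)phenoxy]phenoxy}benzene-1,3-diol (CNP0018313.0) | Oc1cc(O)cc(Oc2c(O)cc(O)cc2Oc2c(O)cc(Oc3c(O)cc(O)cc3Oc3c(O)cc(O)cc3O)cc2O)c1 | target

**Step count and risks**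

Total: 19 steps. Longest linear sequence: 12 steps (steps 1 to 10, then 18 and 19).

Steps most likely to fail:

1. Step 7 (proposed new method). The aryloxymalonate may rest as its unreactive sodium enolate while 10 is used up by self-condensation, or the open-chain intermediate may close through oxygen to a pyranone that does not revert. The fallback uses only SNAr and Baeyer–Villiger chemistry and sets out from 2. Exhaustive benzylation (BnBr, K2CO3, DMF, 70 °C) should give 2,4,6-tris(benzyloxy)benzaldehyde F1. Oxidation with mCPBA and methanolysis should lead, through 2,4,6-tris(benzyloxy)phenyl formate F2, to 2,4,6-tris(benzyloxy)phenol F3. Its caesium salt should displace the fluoride of 20 (Cs2CO3, DMSO, 100 °C) to give 2,4-bis(benzyloxy)-6-[2,4,6-tris(benzyloxy)phenoxy]benzaldehyde F4. A second mCPBA oxidation and methanolysis, through 2,4-bis(benzyloxy)-6-[2,4,6-tris(benzyloxy)phenoxy]phenyl formate F5, comes back to the route at 16.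

2. Step 18. Oxidative addition of the electron-rich bromide may be slow, so that the hindered, easily oxidised phenoxide is degraded or the bromide is reduced before the ether forms. The fallback sets out from 29. Palladium-catalysed borylation (Pd(OAc)2, XPhos, B2(OH)4, KOAc, EtOH, 80 °C) should give {3,5-bis(benzyloxy)-4-{3,5-bis(benzyloxy)-2-[3,5-bis(benzyloxy)phenoxy]phenoxy}phenyl}boronic acid F6. This is then joined to 16 by Chan–Lam coupling at room temperature (Cu(OAc)2, pyridine, 4 Å MS, CH2Cl2, O2), coming back to the route at 30.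

3. Step 15. Addition of the di-ortho-substituted phenoxide may be too slow because two alkoxy donors damp the activation by the formyl group, and the aldehyde may decompose under hot base. The fallback sets out from 24 and changes the order of bond formation. Commercial 2,6-difluoro-4-hydroxybenzaldehyde is benzylated (BnBr, K2CO3, DMF) to 4-(benzyloxy)-2,6-difluorobenzaldehyde F7, which carries one donor fewer and a second activating fluorine. Phenol 24 should displace one of its two equivalent fluorines under milder conditions (Cs2CO3, DMF, 60 °C) to give 4-(benzyloxy)-2-[2,6-bis(benzyloxy)-4-bromophenoxy]-6-fluorobenzaldehyde F8. Sodium benzyloxide (BnOH, NaH, THF–DMF) then replaces the remaining fluorine as in step 13, coming back to the route at 25.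

Further compounds
F1 | step 7 | 2,4,6-tris(benzyloxy)benzaldehyde | O=Cc1c(OCc2ccccc2)cc(OCc2ccccc2)cc1OCc1ccccc1
F2 | step 7 | 2,4,6-tris(benzyloxy)phenyl formate | O=COc1c(OCc2ccccc2)cc(OCc2ccccc2)cc1OCc1ccccc1
F3 | step 7 | 2,4,6-tris(benzyloxy)phenol | Oc1c(OCc2ccccc2)cc(OCc2ccccc2)cc1OCc1ccccc1
F4 | step 7 | 2,4-bis(benzyloxy)-6-[2,4,6-tris(benzyloxy)phenoxy]benzaldehyde | O=Cc1c(Oc2c(OCc3ccccc3)cc(OCc3ccccc3)cc2OCc2ccccc2)cc(OCc2ccccc2)cc1OCc1ccccc1
F5 | step 7 | 2,4-bis(benzyloxy)-6-[2,4,6-tris(benzyloxy)phenoxy]phenyl formate | O=COc1c(Oc2c(OCc3ccccc3)cc(OCc3ccccc3)cc2OCc2ccccc2)cc(OCc2ccccc2)cc1OCc1ccccc1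
F6 | step 18 | {3,5-bis(benzyloxy)-4-{3,5-bis(benzyloxy)-2-[3,5-bis(benzyloxy)phenoxy]phenoxy}phenyl}boronic acid | OB(O)c1cc(OCc2ccccc2)c(Oc2cc(OCc3ccccc3)cc(OCc3ccccc3)c2Oc2cc(OCc3ccccc3)cc(OCc3ccccc3)c2)c(OCc2ccccc2)c1
F7 | step 15 | 4-(benzyloxy)-2,6-difluorobenzaldehyde | O=Cc1c(F)cc(OCc2ccccc2)cc1F
F8 | step 15 | 4-(benzyloxy)-2-[2,6-bis(benzyloxy)-4-bromophenoxy]-6-fluorobenzaldehyde | O=Cc1c(F)cc(OCc2ccccc2)cc1Oc1c(OCc2ccccc2)cc(Br)cc1OCc1ccccc1
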